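The ratio of substrate left at 120 min, blue over grey, was 1.03, though blue held 1.50 times grey's substrate charge. So I treated the percentage loss in these runs as first order. Grey and red, with different solid reagent charges, read 68.7% and 68.6% at that time. From grey, the substrate would halve in 3.69 h. I call this time T, the apparent half-life.

| flask | substrate | solid reagent | remark | time |
|---|---|---|---|---|
| grey | 0.10 M | 0.052 M | run made earlier |  |
| red | 0.10 M | 0.079 M | run made earlier |  |
| blue | 0.15 M | 0.105 M | run made earlier |  |
| dawn | 0.10 M | 0.105 M |  | 2.5 h |
| spring | 0.10 M | 0.105 M |  | 5.0 h |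

| run | time / min | substrate / % | target / % | side product / % | intermediate / % |
|---|---|---|---|---|---|
| grey | 10.0 | 97.7 | 1.0 | 0.2 | 0 |
| grey | 15.0 | 99.1 | 2.3 | 0.3 | 1.3 |
| grey | 25.0 | 93.4 | 3.6 | 0 | 1.1 |
| grey | 40.0 | 91.1 | 6.0 | 0 | 4.4 |
| grey | 80.0 | 80.8 | 6.7 | 0 | 11.6 |
| grey | 120 | 68.7 | 12.5 | 0.3 | 16.3 |
| red | 10.0 | 97.5 | 1.1 | 1.1 | 0.9 |
| red | 15.0 | 96.3 | 2.6 | 0 | 1.1 |
| red | 25.0 | 93.4 | 4.0 | 0.4 | 1.0 |
| red | 40.0 | 90.5 | 5.7 | 0.6 | 3.5 |
| red | 80.0 | 79.6 | 11.0 | 0 | 10.7 |
| red | 120 | 68.6 | 14.3 | 0 | 18.9 |
| blue | 25.0 | 94.4 | 5.6 | 1.8 | 0.9 |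
| blue | 50.0 | 88.0 | 6.5 | 0 | 4.6 |
| blue | 80.0 | 79.4 | 9.4 | 0 | 10.7 |
| blue | 90.0 | 78.4 | 11.8 | 0 | 12.5 |
| blue | 120 | 70.7 | 11.5 | 1.1 | 19.7 |

(each reading ± 1 percentage point)

- solid, in amounts per volume of the solution: solid reagent
- at the start none of the solid reagent is in solution

* which of these there is most of at the end, counted by the substrate in it, dawn (substrate / side product / intermediate / target)
* which of these there is most of at the end, counted by the substrate in it, spring (substrate / side product / intermediate / target)
* final amount of the leader among these, as a percentage of the substrate charged, in dawn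
* final amount of the leader among these, as a percentage of the substrate charged, in spring

The ladder in grey ran as follows, and both read rungs came before T.

| Time | Grey flask |
|---|---|
| 25.0 min | intermediate 1.1%, below target 3.6% |
| 80.0 min | intermediate 11.6%, above target 6.7% |
| 3.69 h | substrate at half, by my count |

Dawn lasted 0.677 half-lives, so my count gave 62.5% substrate. That was more than the remaining 37.5% together, so I expected substrate to lead dawn. Spring lasted 1.35 half-lives, so my count gave 39.1%. I held target at red's last 14.3% and neglected side product. My count then gave intermediate 46.6%, more than substrate. This was extrapolation past the runs.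

The forecast gave substrate at 62% for dawn and intermediate at 49% for spring, and said “Solid loading has no visible effect”. My dawn figure stood 0.50 percentage points above it, and my spring figure 2.4 points below it.

The flasks gave substrate at 59.9% in dawn and intermediate at 50.6% in spring.

    substrate ⇌ target (K = 0.320, k = 0.00170 /min)
    partner + intermediate → side product (k = 0.00370 /M/min)
    solid reagent ⇌ partner, rate k3*(cs3 - [partner]) while solid is left; crystals form when [partner] > cs3 (solubility = 0.0920 M, k = 0.00820 /min)
    substrate + partner ⇌ intermediate (K = 150 /M, k = 0.0780 /M/min)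

Spring's substrate ended at 34.2%, against my 39.1%, so its T reads 3.23 h, not 3.69 h. The neighbour flask is spring with solid reagent cut to 0.063 M, below the 0.10 M of substrate, which makes solid reagent the limiting reagent by charge. My count gave that neighbour flask the same 39.1%. It ended at 44.9%, so its T reads 4.32 h, longer than spring's. In that neighbour flask, substrate led at 44.9%, above intermediate at 39.4%.

(Readings and results stem from a simulated flask from invented constants, noise included.)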